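## Retrosynthetic overview

1. The last C–C bond is a Stille coupling between an (E)-vinylstannane on the epoxyquinol core and a (2E,4E)-5-bromodienamide that already carries the aminohydroxycyclopentenone ring (bought as cyclopentane-1,3-dione).
2. The enamide C–N bond comes from copper-catalysed amidation of a 2-iodocyclohexenone with (2E,4R)-2,4-dimethyloct-2-enamide (Evans methylation, Wittig).
3. The six-membered ring is closed by intramolecular aldol condensation of an acyclic 1,5-keto aldehyde (methyl ketone onto a quaternary α-silyloxy aldehyde) that already holds all three core stereocentres.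
4. Sharpless epoxidation of a 2-alkynyl allylic alcohol fixes the tertiary carbinol; hydroxyl-directed epoxidation of the derived Z-allylic alcohol places the oxirane anti to the hydroxyl.
5. Ring order: oxirane (acyclic stage), then cyclohexenone (aldol); the cyclopentenone ring is present from the start.

Assumption: the SMILES is read as the (1S,5R,6R)-7-oxabicyclo[4.1.0]heptenone core (C-5 hydroxyl anti to the epoxide, triene chain syn to it) bearing a (2E,4R)-2,4-dimethyloct-2-enoyl amide.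

## Route

### Upper amide (steps 1–6)

Step 1
Reactants: 1 (R)-4-benzyl-1,3-oxazolidin-2-one; 2 hexanoyl chloride
Product: 3 (R)-4-benzyl-3-hexanoyl-1,3-oxazolidin-2-one
Conditions: n-BuLi, THF, −78 °C; then 2, −78 → 0 °C
Reagents that add atoms: none
Why: N-acylation of the lithiated Evans auxiliary (nucleophilic acyl substitution) touches no stereocentre.

Step 2
Reactants: 3 N-hexanoyl oxazolidinone
Product: 4 (R)-4-benzyl-3-[(2R)-2-methylhexanoyl]-1,3-oxazolidin-2-one
Conditions: NaN(SiMe3)2, THF, −78 °C; MeI, −78 °C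
Reagents that add atoms: iodomethane, CI
Why: Evans asymmetric alkylation, in which the chelated Z-enolate is methylated on the face opposite the benzyl group, sets the (R) methyl-bearing centre.

Step 3
Reactants: 4 methylated imide
Product: 5 (R)-2-methylhexan-1-ol
Conditions: LiBH4, H2O (1.1 equiv), Et2O, 0 °C
Reagents that add atoms: none
Why: Hydride reduction of the imide releases the primary alcohol without epimerisation and returns the auxiliary.

Step 4
Reactants: 5 (R)-2-methylhexan-1-ol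
Product: 7 ethyl (2E,4R)-2,4-dimethyloct-2-enoate, via (R)-2-methylhexanal 6 (not isolated)
Conditions: Pr4N[RuO4] (5 mol%), N-methylmorpholine N-oxide, 4 Å MS, CH2Cl2, rt; then Ph3P=C(Me)CO2Et, rt → 40 °C
Reagents that add atoms: ethyl 2-(triphenyl-λ5-phosphanylidene)propanoate, CCOC(=O)C(C)=P(c1ccccc1)(c1ccccc1)c1ccccc1
Why: Ley–Griffith oxidation followed in the same flask by Wittig olefination with a stabilised ylide gives the E trisubstituted enoate and avoids handling the volatile, epimerisable aldehyde.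

Step 5
Reactants: 7 ethyl ester
Product: 8 (2E,4R)-2,4-dimethyloct-2-enoic acid
Conditions: LiOH, THF/MeOH/H2O, 45 °C; then 1 M HCl
Reagents that add atoms: lithium hydroxide, [Li+].[OH-]
Why: Saponification leaves the γ stereocentre and the E alkene untouched.

Step 6
Reactants: 8 enoic acid
Product: 10 (2E,4R)-2,4-dimethyloct-2-enamide, via acyl chloride 9 (not isolated)
Conditions: (COCl)2, DMF (cat.), CH2Cl2, 0 °C → rt; concentrate; NH3 (0.5 M in dioxane), THF, 0 °C
Reagents that add atoms: ammonia, N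
Why: Acid chloride formation and aminolysis (nucleophilic acyl substitution) give the primary amide needed for the later C–N coupling.

### Lower bromodienamide (steps 7–12)

Step 7
Reactants: 11 pyridine–sulfur trioxide complex (pyridinium-1-sulfonate)
Product: 12 potassium (1E,3E)-5-oxopenta-1,3-dien-1-olate (glutaconaldehyde potassium salt)
Conditions: KOH (aq.), −20 → 40 °C; cool, filter
Reagents that add atoms: potassium hydroxide, [K+].[OH-]
Why: Hydroxide opens the N-sulfonylpyridinium ring (Zincke-type ring opening) and hydrolyses the N-sulfonyl imine to the stable all-trans dienolate.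

Step 8
Reactants: 12 glutaconaldehyde potassium salt
Product: 13 (2E,4E)-5-bromopenta-2,4-dienal
Conditions: PPh3, Br2, CH2Cl2, 0 °C; then 12, 0 °C → rt
Reagents that add atoms: bromine (delivered as Ph3PBr2 made in the flask), BrBr
Why: Deoxybromination of the enolate oxygen by the bromophosphonium salt (addition–elimination on the vinylogous formyl system) gives the thermodynamically favoured E,E bromodienal.

Step 9
Reactants: 13 bromodienal
Product: 14 (2E,4E)-5-bromopenta-2,4-dienoic acid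
Conditions: NaClO2, NaH2PO4, 2-methylbut-2-ene, t-BuOH/H2O, 0 °C → rt
Reagents that add atoms: sodium chlorite, [Na+].[O-]Cl=O
Why: Pinnick oxidation converts the enal into the acid without touching the diene or the vinyl bromide.

Step 10
Reactants: 15 cyclopentane-1,3-dione
Product: 16 2-nitrocyclopentane-1,3-dione (enol form)
Conditions: fuming HNO3, Et2O, 0 °C
Reagents that add atoms: nitric acid, O[N+](=O)[O-]
Why: Electrophilic nitration of the enol takes place at the doubly activated C-2 position.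

Step 11
Reactants: 16 nitro dione
Product: 17 2-amino-3-hydroxycyclopent-2-en-1-one hydrochloride
Conditions: H2 (1 atm), Pd/C, HCl (1.1 equiv), MeOH, rt
Reagents that add atoms: hydrogen chloride, Cl
Why: Catalytic hydrogenation reduces the nitro group and the air-sensitive aminodione is trapped as its hydrochloride.

Step 12
Reactants: 14 bromodienoic acid; 17 aminodione hydrochloride
Product: 19 (2E,4E)-5-bromo-N-(2-hydroxy-5-oxocyclopent-1-en-1-yl)penta-2,4-dienamide, via acyl chloride 18 (not isolated)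
Conditions: (COCl)2, DMF (cat.), CH2Cl2, 0 °C → rt; concentrate; 17, Et3N (2.2 equiv), CH2Cl2, 0 °C → rt
Reagents that add atoms: none
Why: N-acylation of the aminodione (nucleophilic acyl substitution, any O-acyl isomer rearranging to the amide) gives the bromodiene partner for the final Stille coupling.

### Core and endgame (steps 13–30)

Step 13
Reactants: 20 (R)-but-3-yn-2-ol; 21 4-methoxybenzyl chloride
Product: 22 1-{[(2R)-but-3-yn-2-yloxy]methyl}-4-methoxybenzene
Conditions: NaH, Bu4NI (cat.), THF/DMF, 0 °C → rt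
Reagents that add atoms: none
Why: Williamson etherification protects the carbinol, which is only a latent methyl ketone (one enantiomer is used so that all intermediates are single diastereomers).

Step 14
Reactants: 22 propargylic ether; 23 2-bromoprop-2-en-1-ol
Product: 24 (5R)-5-[(4-methoxybenzyl)oxy]-2-methylidenehex-3-yn-1-ol
Conditions: Pd(PPh3)4 (3 mol%), CuI (6 mol%), Et3N, THF, rt
Reagents that add atoms: none
Why: Sonogashira coupling of the vinyl bromide with the terminal alkyne assembles the six-carbon chain as a 2-substituted allylic alcohol.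

Step 15
Reactants: 24 enynol
Product: 25 [(2R)-2-{(3R)-3-[(4-methoxybenzyl)oxy]but-1-yn-1-yl}oxiran-2-yl]methanol
Conditions: Ti(OiPr)4 (10 mol%), D-(−)-diethyl tartrate (13 mol%), t-BuOOH, 4 Å MS, CH2Cl2, −20 °C
Reagents that add atoms: tert-butyl hydroperoxide, CC(C)(C)OO
Why: Sharpless asymmetric epoxidation of the 1,1-disubstituted allylic alcohol with the D-tartrate catalyst delivers oxygen to the face that makes the quaternary centre (R), the future carbinol carbon of the core.

Step 16
Reactants: 25 alkynyl epoxy alcohol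
Product: 26 [(2R)-2-{(1Z,3R)-3-[(4-methoxybenzyl)oxy]but-1-en-1-yl}oxiran-2-yl]methanol
Conditions: H2 (1 atm), Pd/CaCO3 poisoned with Pb(OAc)2, quinoline, EtOAc, rt
Reagents that add atoms: none
Why: Lindlar semi-hydrogenation (syn addition of H2) gives the Z alkene needed for a cis epoxide and for ring closure.

Step 17
Reactants: 26 epoxy alcohol
Product: 27 (2S)-2-{(1Z,3R)-3-[(4-methoxybenzyl)oxy]but-1-en-1-yl}oxirane-2-carbaldehyde
Conditions: Pr4N[RuO4] (5 mol%), N-methylmorpholine N-oxide, 4 Å MS, CH2Cl2, 0 °C → rt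
Reagents that add atoms: none
Why: Ley–Griffith oxidation under neutral conditions gives the non-enolisable epoxy aldehyde (the descriptor changes only through CIP priorities).

Step 18
Reactants: 27 epoxy aldehyde
Product: 28 (2R)-2-ethynyl-2-{(1Z,3R)-3-[(4-methoxybenzyl)oxy]but-1-en-1-yl}oxirane
Conditions: dimethyl (1-diazo-2-oxopropyl)phosphonate, K2CO3, MeOH, 0 °C → rt
Reagents that add atoms: dimethyl (1-diazo-2-oxopropyl)phosphonate, COP(=O)(OC)C(=[N+]=[N-])C(C)=O
Why: Ohira–Bestmann (Seyferth–Gilbert) homologation turns the aldehyde into the terminal alkyne that later carries the triene, without touching the quaternary centre.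

Step 19
Reactants: 28 ethynyl vinyl oxirane; 29 4-methoxybenzyl alcohol
Product: 30 (2R,3Z,5R)-2-ethynyl-1,5-bis[(4-methoxybenzyl)oxy]hex-3-en-2-ol
Conditions: NaH (0.3 equiv), 29 (5 equiv), DMF, 50 °C
Reagents that add atoms: none
Why: Base-mediated SN2 opening of the 2,2-disubstituted epoxide at its CH2 terminus leaves the C–O bond at the quaternary carbon intact, so the tertiary alcohol keeps the Sharpless-derived configuration.

Step 20
Reactants: 30 Z-allylic tertiary alcohol
Product: 31 (2R)-2-[(2R,3R)-3-{(1R)-1-[(4-methoxybenzyl)oxy]ethyl}oxiran-2-yl]-1-[(4-methoxybenzyl)oxy]but-3-yn-2-ol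
Conditions: mCPBA, CH2Cl2, 0 °C
Reagents that add atoms: 3-chloroperoxybenzoic acid, OOC(=O)c1cccc(Cl)c1
Why: In this hydroxyl-directed (Henbest) epoxidation, allylic 1,3-strain places the slim ethynyl group in the alkene plane, so the hydrogen-bonded peracid attacks the face that becomes anti to the hydroxyl once the chain is folded into the ring, which sets both oxirane carbons as a cis epoxide.

Step 21
Reactants: 31 epoxy alcohol
Product: 32 triethyl{[(2R)-2-[(2R,3R)-3-{(1R)-1-[(4-methoxybenzyl)oxy]ethyl}oxiran-2-yl]-1-[(4-methoxybenzyl)oxy]but-3-yn-2-yl]oxy}silane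
Conditions: Et3SiOTf, 2,6-lutidine, CH2Cl2, −78 → 0 °C
Reagents that add atoms: triethylsilyl trifluoromethanesulfonate, CC[Si](CC)(CC)OS(=O)(=O)C(F)(F)F
Why: Silylation of the hindered tertiary alcohol under non-basic conditions avoids Payne rearrangement and protects the carbinol for the steps that follow.

Step 22
Reactants: 32 silyl ether
Product: 33 triethyl{(3R)-3-[(2R,3R)-3-{(1R)-1-[(4-methoxybenzyl)oxy]ethyl}oxiran-2-yl]-4-[(4-methoxybenzyl)oxy]-3-[(triethylsilyl)oxy]but-1-yn-1-yl}silane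
Conditions: n-BuLi (1.05 equiv), THF, −78 °C; Et3SiCl, −78 → 0 °C
Reagents that add atoms: chlorotriethylsilane, CC[Si](Cl)(CC)CC
Why: Deprotonation and C-silylation of the terminal alkyne shields it from iodine and from copper acetylide chemistry in steps 26 and 27.

Step 23
Reactants: 33 bis-silyl compound
Product: 34 (2R)-2-[(2R,3R)-3-[(1R)-1-hydroxyethyl]oxiran-2-yl]-2-[(triethylsilyl)oxy]-4-(triethylsilyl)but-3-yn-1-ol
Conditions: DDQ (2.6 equiv), CH2Cl2/pH 7 buffer (10:1), 0 °C → rt
Reagents that add atoms: none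
Why: Oxidative cleavage of both 4-methoxybenzyl ethers (hydride abstraction, then hydrolysis of the oxocarbenium ion) leaves the silyl groups, epoxide and alkyne untouched.

Step 24
Reactants: 34 diol
Product: 35 (2S)-2-[(2R,3S)-3-acetyloxiran-2-yl]-2-[(triethylsilyl)oxy]-4-(triethylsilyl)but-3-ynal
Conditions: (COCl)2, DMSO, CH2Cl2, −78 °C; Et3N, −78 → 0 °C
Reagents that add atoms: none
Why: Swern oxidation activates both hydroxyls before base is added, so the primary and secondary alcohols are oxidised together, no lactol or lactone can form, and the auxiliary carbinol centre is erased.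

Step 25
Reactants: 35 epoxy keto aldehyde
Product: 37 (1S,5S,6R)-5-[(triethylsilyl)oxy]-5-[(triethylsilyl)ethynyl]-7-oxabicyclo[4.1.0]hept-3-en-2-one, via aldol adduct 36 (not isolated)
Conditions: piperidine (0.3 equiv), AcOH (0.3 equiv), toluene, 45 °C
Reagents that add atoms: none
Why: In this intramolecular aldol condensation (6-enolexo) the methyl ketone is the only enolisable position, the cis epoxide holds the two carbonyl arms together, and E1cB loss of water gives the cyclohexenone without creating or disturbing a stereocentre.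

Step 26
Reactants: 37 enone
Product: 38 (1S,5S,6R)-3-iodo-5-[(triethylsilyl)oxy]-5-[(triethylsilyl)ethynyl]-7-oxabicyclo[4.1.0]hept-3-en-2-one
Conditions: I2, pyridine/CH2Cl2 (1:1), 0 °C → rt
Reagents that add atoms: iodine, II
Why: Johnson α-iodination of the enone (pyridine conjugate addition, iodination of the enolate, elimination) is specific for the α-carbon.

Step 27
Reactants: 38 iodoenone; 10 (2E,4R)-2,4-dimethyloct-2-enamide
Product: 39 (2E,4R)-2,4-dimethyl-N-[(1S,5S,6R)-2-oxo-5-[(triethylsilyl)oxy]-5-[(triethylsilyl)ethynyl]-7-oxabicyclo[4.1.0]hept-3-en-3-yl]oct-2-enamide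
Conditions: CuI (10 mol%), MeNHCH2CH2NHMe (20 mol%), Cs2CO3, THF, 55 °C
Reagents that add atoms: none
Why: Copper-catalysed Goldberg–Buchwald amidation of the electron-poor vinyl iodide with the primary amide forms the enamide C–N bond without moving the double bond.

Step 28
Reactants: 39 silylated enamide
Product: 40 (2E,4R)-N-[(1S,5S,6R)-5-ethynyl-5-hydroxy-2-oxo-7-oxabicyclo[4.1.0]hept-3-en-3-yl]-2,4-dimethyloct-2-enamide
Conditions: Bu4NF (2.5 equiv), AcOH (2.5 equiv), THF, 0 °C → rt
Reagents that add atoms: none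
Why: Buffered fluoride cleaves the O–Si and alkynyl C–Si bonds together, releasing the tertiary alcohol and the terminal alkyne.

Step 29
Reactants: 40 ethynyl carbinol
Product: 41 (2E,4R)-N-{(1S,5S,6R)-5-hydroxy-2-oxo-5-[(E)-2-(tributylstannyl)ethenyl]-7-oxabicyclo[4.1.0]hept-3-en-3-yl}-2,4-dimethyloct-2-enamide
Conditions: Bu3SnH (1.2 equiv, slow addition), PdCl2(PPh3)2 (3 mol%), THF, 0 °C
Reagents that add atoms: tributyltin hydride, CCCC[SnH](CCCC)CCCC
Why: Palladium-catalysed syn hydrostannation places tin on the terminal carbon because the quaternary carbinol blocks the internal position, giving the E vinylstannane.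

Step 30
Reactants: 41 vinylstannane; 19 bromodienamide
Product: 42 (2E,4R)-N-[(1S,5R,6R)-5-hydroxy-5-[(1E,3E,5E)-7-[(2-hydroxy-5-oxocyclopent-1-en-1-yl)amino]-7-oxohepta-1,3,5-trien-1-yl]-2-oxo-7-oxabicyclo[4.1.0]hept-3-en-3-yl]-2,4-dimethyloct-2-enamide
Conditions: PdCl2(MeCN)2 (10 mol%), DMF, rt, dark
Reagents that add atoms: none
Why: Stille coupling joins the two alkenyl partners with retention of both geometries and completes the (1E,3E,5E)-triene under neutral conditions that the epoxyquinol tolerates.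

## Compound list

1 | (R)-4-benzyl-1,3-oxazolidin-2-one | O=C1N[C@H](Cc2ccccc2)CO1 | starting material
2 | hexanoyl chloride | CCCCCC(Cl)=O | starting material
3 | (R)-4-benzyl-3-hexanoyl-1,3-oxazolidin-2-one | CCCCCC(=O)N1[C@H](Cc2ccccc2)COC1=O | intermediate
4 | (R)-4-benzyl-3-[(2R)-2-methylhexanoyl]-1,3-oxazolidin-2-one | CCCC[C@@H](C)C(=O)N1[C@H](Cc2ccccc2)COC1=O | intermediate
5 | (R)-2-methylhexan-1-ol | CCCC[C@@H](C)CO | intermediate
6 | (R)-2-methylhexanal | CCCC[C@@H](C)C=O | intermediate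
7 | ethyl (2E,4R)-2,4-dimethyloct-2-enoate | CCCC[C@@H](C)/C=C(\C)C(=O)OCC | intermediate
8 | (2E,4R)-2,4-dimethyloct-2-enoic acid | CCCC[C@@H](C)/C=C(\C)C(=O)O | intermediate
9 | (2E,4R)-2,4-dimethyloct-2-enoyl chloride | CCCC[C@@H](C)/C=C(\C)C(Cl)=O | intermediate
10 | (2E,4R)-2,4-dimethyloct-2-enamide | CCCC[C@@H](C)/C=C(\C)C(N)=O | intermediate
11 | pyridine–sulfur trioxide complex (pyridinium-1-sulfonate) | [O-]S(=O)(=O)[n+]1ccccc1 | starting material
12 | potassium (1E,3E)-5-oxopenta-1,3-dien-1-olate | [K+].[O-]/C=C/C=C/C=O | intermediate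
13 | (2E,4E)-5-bromopenta-2,4-dienal | O=C/C=C/C=C/Br | intermediate
14 | (2E,4E)-5-bromopenta-2,4-dienoic acid | OC(=O)/C=C/C=C/Br | intermediate
15 | cyclopentane-1,3-dione | O=C1CCC(=O)C1 | starting material
16 | 2-nitrocyclopentane-1,3-dione (enol form) | O=C1CCC(O)=C1[N+](=O)[O-] | intermediate
17 | 2-amino-3-hydroxycyclopent-2-en-1-one hydrochloride | Cl.NC1=C(O)CCC1=O | intermediate
18 | (2E,4E)-5-bromopenta-2,4-dienoyl chloride | ClC(=O)/C=C/C=C/Br | intermediate
19 | (2E,4E)-5-bromo-N-(2-hydroxy-5-oxocyclopent-1-en-1-yl)penta-2,4-dienamide | O=C(/C=C/C=C/Br)NC1=C(O)CCC1=O | intermediate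
20 | (R)-but-3-yn-2-ol | C#C[C@@H](C)O | starting material
21 | 4-methoxybenzyl chloride | COc1ccc(CCl)cc1 | starting material
22 | 1-{[(2R)-but-3-yn-2-yloxy]methyl}-4-methoxybenzene | C#C[C@@H](C)OCc1ccc(OC)cc1 | intermediate
23 | 2-bromoprop-2-en-1-ol | OCC(Br)=C | starting material
24 | (5R)-5-[(4-methoxybenzyl)oxy]-2-methylidenehex-3-yn-1-ol | OCC(=C)C#C[C@@H](C)OCc1ccc(OC)cc1 | intermediate
25 | [(2R)-2-{(3R)-3-[(4-methoxybenzyl)oxy]but-1-yn-1-yl}oxiran-2-yl]methanol | OC[C@]1(C#C[C@@H](C)OCc2ccc(OC)cc2)CO1 | intermediate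
26 | [(2R)-2-{(1Z,3R)-3-[(4-methoxybenzyl)oxy]but-1-en-1-yl}oxiran-2-yl]methanol | OC[C@]1(/C=C\[C@@H](C)OCc2ccc(OC)cc2)CO1 | intermediate
27 | (2S)-2-{(1Z,3R)-3-[(4-methoxybenzyl)oxy]but-1-en-1-yl}oxirane-2-carbaldehyde | O=C[C@]1(/C=C\[C@@H](C)OCc2ccc(OC)cc2)CO1 | intermediate
28 | (2R)-2-ethynyl-2-{(1Z,3R)-3-[(4-methoxybenzyl)oxy]but-1-en-1-yl}oxirane | C#C[C@]1(/C=C\[C@@H](C)OCc2ccc(OC)cc2)CO1 | intermediate
29 | 4-methoxybenzyl alcohol | COc1ccc(CO)cc1 | starting material
30 | (2R,3Z,5R)-2-ethynyl-1,5-bis[(4-methoxybenzyl)oxy]hex-3-en-2-ol | C#C[C@@](O)(COCc1ccc(OC)cc1)/C=C\[C@@H](C)OCc1ccc(OC)cc1 | intermediate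
31 | (2R)-2-[(2R,3R)-3-{(1R)-1-[(4-methoxybenzyl)oxy]ethyl}oxiran-2-yl]-1-[(4-methoxybenzyl)oxy]but-3-yn-2-ol | C#C[C@@](O)(COCc1ccc(OC)cc1)[C@@H]2O[C@@H]2[C@@H](C)OCc3ccc(OC)cc3 | intermediate
32 | triethyl{[(2R)-2-[(2R,3R)-3-{(1R)-1-[(4-methoxybenzyl)oxy]ethyl}oxiran-2-yl]-1-[(4-methoxybenzyl)oxy]but-3-yn-2-yl]oxy}silane | C#C[C@@](O[Si](CC)(CC)CC)(COCc1ccc(OC)cc1)[C@@H]2O[C@@H]2[C@@H](C)OCc3ccc(OC)cc3 | intermediate
33 | triethyl{(3R)-3-[(2R,3R)-3-{(1R)-1-[(4-methoxybenzyl)oxy]ethyl}oxiran-2-yl]-4-[(4-methoxybenzyl)oxy]-3-[(triethylsilyl)oxy]but-1-yn-1-yl}silane | CC[Si](CC)(CC)C#C[C@@](O[Si](CC)(CC)CC)(COCc1ccc(OC)cc1)[C@@H]2O[C@@H]2[C@@H](C)OCc3ccc(OC)cc3 | intermediate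
34 | (2R)-2-[(2R,3R)-3-[(1R)-1-hydroxyethyl]oxiran-2-yl]-2-[(triethylsilyl)oxy]-4-(triethylsilyl)but-3-yn-1-ol | CC[Si](CC)(CC)C#C[C@@](O[Si](CC)(CC)CC)(CO)[C@@H]1O[C@@H]1[C@@H](C)O | intermediate
35 | (2S)-2-[(2R,3S)-3-acetyloxiran-2-yl]-2-[(triethylsilyl)oxy]-4-(triethylsilyl)but-3-ynal | CC[Si](CC)(CC)C#C[C@@](O[Si](CC)(CC)CC)(C=O)[C@@H]1O[C@@H]1C(C)=O | intermediate
36 | (1S,5R,6R)-4-hydroxy-5-[(triethylsilyl)oxy]-5-[(triethylsilyl)ethynyl]-7-oxabicyclo[4.1.0]heptan-2-one (aldol adduct, C-4 epimers) | O=C1CC(O)[C@](O[Si](CC)(CC)CC)(C#C[Si](CC)(CC)CC)[C@@H]2O[C@H]12 | intermediate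
37 | (1S,5S,6R)-5-[(triethylsilyl)oxy]-5-[(triethylsilyl)ethynyl]-7-oxabicyclo[4.1.0]hept-3-en-2-one | O=C1C=C[C@](O[Si](CC)(CC)CC)(C#C[Si](CC)(CC)CC)[C@@H]2O[C@H]12 | intermediate
38 | (1S,5S,6R)-3-iodo-5-[(triethylsilyl)oxy]-5-[(triethylsilyl)ethynyl]-7-oxabicyclo[4.1.0]hept-3-en-2-one | O=C1C(I)=C[C@](O[Si](CC)(CC)CC)(C#C[Si](CC)(CC)CC)[C@@H]2O[C@H]12 | intermediate
39 | (2E,4R)-2,4-dimethyl-N-[(1S,5S,6R)-2-oxo-5-[(triethylsilyl)oxy]-5-[(triethylsilyl)ethynyl]-7-oxabicyclo[4.1.0]hept-3-en-3-yl]oct-2-enamide | CCCC[C@@H](C)/C=C(\C)C(=O)NC1=C[C@](O[Si](CC)(CC)CC)(C#C[Si](CC)(CC)CC)[C@@H]2O[C@@H]2C1=O | intermediate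
40 | (2E,4R)-N-[(1S,5S,6R)-5-ethynyl-5-hydroxy-2-oxo-7-oxabicyclo[4.1.0]hept-3-en-3-yl]-2,4-dimethyloct-2-enamide | CCCC[C@@H](C)/C=C(\C)C(=O)NC1=C[C@](O)(C#C)[C@@H]2O[C@@H]2C1=O | intermediate
41 | (2E,4R)-N-{(1S,5S,6R)-5-hydroxy-2-oxo-5-[(E)-2-(tributylstannyl)ethenyl]-7-oxabicyclo[4.1.0]hept-3-en-3-yl}-2,4-dimethyloct-2-enamide | CCCC[C@@H](C)/C=C(\C)C(=O)NC1=C[C@](O)(/C=C/[Sn](CCCC)(CCCC)CCCC)[C@@H]2O[C@@H]2C1=O | intermediate
42 | (2E,4R)-N-[(1S,5R,6R)-5-hydroxy-5-[(1E,3E,5E)-7-[(2-hydroxy-5-oxocyclopent-1-en-1-yl)amino]-7-oxohepta-1,3,5-trien-1-yl]-2-oxo-7-oxabicyclo[4.1.0]hept-3-en-3-yl]-2,4-dimethyloct-2-enamide | CCCC[C@@H](C)/C=C(\C)C(=O)NC1=C[C@](O)(/C=C/C=C/C=C/C(=O)NC2=C(O)CCC2=O)[C@@H]2O[C@@H]2C1=O | target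

## Step count and risks

Total steps: 30. Longest linear sequence: 18 (steps 13–30, from 20 to 42).

Steps most likely to fail:

**Step 20 (directed epoxidation).** The face selectivity rests on one conformational preference of an acyclic tertiary allylic alcohol, and the wrong epoxide would give the syn-hydroxy epoxide series. The fallback sets out from 30 and returns at 31. Deprotonation with LiN(SiMe3)2 and trapping with Boc2O gives the tert-butyl carbonate F1. IBr in toluene at −80 °C closes the carbonate carbonyl oxygen onto the alkene anti to iodine and gives the iodo cyclic carbonate F2. K2CO3 in MeOH cleaves the carbonate, and the freed secondary alkoxide displaces iodide to give 31. Peracid delivery is thereby replaced by an iodocarbonation and epoxide closure whose face selectivity is fixed in a five-membered cyclic transition state.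

**Step 25 (aldol condensation).** The amine catalyst may open the epoxy ketone, or the reaction may stop at the aldol stage. The fallback sets out from 35 and returns at 37. Bu2BOTf and i-Pr2NEt at −78 °C form the boron enolate of the methyl ketone, which adds to the aldehyde; oxidative work-up gives aldol 36, now isolated. MsCl and Et3N convert 36 into the methanesulfonate F3, and DBU eliminates it to 37. A stoichiometric preformed enolate and a separate elimination replace the one-pot amine-catalysed condensation.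

**Step 27 (copper-catalysed amidation).** The hindered, base-sensitive iodoenone may couple poorly with the primary amide. The fallback sets out from 38 and returns at 39. Exchange of iodide for azide (NaN3, CuI cat., MeNHCH2CH2NHMe, DMSO, rt) gives the vinyl azide F4. PMe3 in THF gives the iminophosphorane F5, which is acylated in the same flask with acyl chloride 9 and hydrolysed on aqueous work-up to 39. Nitrogen is thus brought in as azide and acylated afterwards, not coupled as the amide.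

## Further compounds

F1 | step 20 | tert-butyl (2R,3Z,5R)-2-ethynyl-1,5-bis[(4-methoxybenzyl)oxy]hex-3-en-2-yl carbonate | C#C[C@@](OC(=O)OC(C)(C)C)(COCc1ccc(OC)cc1)/C=C\[C@@H](C)OCc1ccc(OC)cc1
F2 | step 20 | (4R,5S)-4-ethynyl-5-{(1S,2R)-1-iodo-2-[(4-methoxybenzyl)oxy]propyl}-4-{[(4-methoxybenzyl)oxy]methyl}-1,3-dioxolan-2-one | C#C[C@]1(COCc2ccc(OC)cc2)OC(=O)O[C@@H]1[C@@H](I)[C@@H](C)OCc1ccc(OC)cc1
F3 | step 25 | (1S,6R)-2-oxo-5-[(triethylsilyl)oxy]-5-[(triethylsilyl)ethynyl]-7-oxabicyclo[4.1.0]heptan-4-yl methanesulfonate (C-5 as in 36, C-4 epimers) | O=C1CC(OS(C)(=O)=O)[C@](O[Si](CC)(CC)CC)(C#C[Si](CC)(CC)CC)[C@@H]2O[C@H]12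
F4 | step 27 | (1S,5S,6R)-3-azido-5-[(triethylsilyl)oxy]-5-[(triethylsilyl)ethynyl]-7-oxabicyclo[4.1.0]hept-3-en-2-one | O=C1C(N=[N+]=[N-])=C[C@](O[Si](CC)(CC)CC)(C#C[Si](CC)(CC)CC)[C@@H]2O[C@H]12
F5 | step 27 | (1S,5S,6R)-5-[(triethylsilyl)oxy]-5-[(triethylsilyl)ethynyl]-3-[(trimethyl-λ5-phosphanylidene)amino]-7-oxabicyclo[4.1.0]hept-3-en-2-one | O=C1C(N=P(C)(C)C)=C[C@](O[Si](CC)(CC)CC)(C#C[Si](CC)(CC)CC)[C@@H]2O[C@H]12
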